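**Retrosynthetic overview**
1. Target 11 is 2β-acetoxylabda-8(17),13E-dien-15-oic acid of the normal labdane series (2R,5S,9S,10S). Rings A and B with C5, C9 and C10 are bought intact in (−)-sclareol 1, so no ring is formed.
2. Key disconnection C2–O: electrochemical C–H oxygenation of hydroxy enoate 4 gives 2-ketone 5; hydride delivery to the α face of ring A later sets the 2β oxygen.
3. C13=C14: Horner–Wadsworth–Emmons olefination of methyl ketone 2 (oxidative cleavage of the vinyl carbinol of 1) with phosphonate 3.
4. C8=C17: anti-elimination of the 8α-OH, kept saturated until after the C–H oxidation; the tert-butyl ester is removed last.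

Assumption: labdane numbering is used throughout; β is the face of the C10 methyl group (C20), α the opposite face.

**Step 1**
Reactants: 1 (−)-sclareol
Product: 2 8α-hydroxy-14,15-dinorlabdan-13-one
Conditions: KMnO4 (4 equiv), BnEt3NCl (cat.), CH2Cl2/H2O, 0 °C to rt
Reagents that add atoms: none
Why: Permanganate oxidative cleavage of the vinyl carbinol (alkene cleavage, then oxidative decarboxylation) removes C14 and C15 as carbonate and turns the C13 carbinol into the methyl ketone with its own oxygen, while the saturated decalin and the tertiary 8α-OH are inert and C5, C8, C9 and C10 are untouched.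

**Step 2**
Reactants: 2 8α-hydroxy-14,15-dinorlabdan-13-one; 3 tert-butyl diethylphosphonoacetate
Product: 4 tert-butyl (13E)-8α-hydroxylabd-13-en-15-oate
Conditions: NaH, THF, 0 °C to 50 °C
Reagents that add atoms: tert-butyl diethylphosphonoacetate (3), CCOP(=O)(CC(=O)OC(C)(C)C)OCC
Why: Horner–Wadsworth–Emmons olefination of the unhindered methyl ketone with the preformed sodium phosphonate; reversible addition and the bulky tert-butyl ester favour the E-alkene (about 6:1 expected, Z isomer removed by chromatography), and the tertiary alcohol is too weakly acidic to interfere.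

**Step 3**
Reactants: 4 tert-butyl (13E)-8α-hydroxylabd-13-en-15-oate
Product: 5 tert-butyl (13E)-8α-hydroxy-2-oxolabd-13-en-15-oate
Conditions: quinuclidine (1 equiv), Me4NBF4, HFIP, MeCN, O2 (1 atm), RVC anode, Ni cathode, undivided cell, constant current, rt
Reagents that add atoms: dioxygen, O=O
Why: Proposed new method: anodic oxidation of quinuclidine gives its aminium radical cation, a strongly electrophilic hydrogen-atom abstractor that should take the most hydridic, least hindered methylene hydrogen (C2 of ring A, remote from the HFIP-hydrogen-bonded 8α-OH that inductively deactivates C6, C7 and C9) while sparing the enoate, because its allylic C12–H and C16–H are vinylogous α-hydrogens of an ester (polarity-mismatched) and its electron-poor C=C does not add an electrophilic N-radical; the C2 radical is trapped by O2 and the peroxyl radical collapses to the ketone, which deactivates ring A against over-oxidation, with no stereocenter formed; the closest known reaction type is the quinuclidine-mediated electrochemical oxidation of unactivated methylene C–H bonds in saturated terpenoids (sclareolide to 2-oxosclareolide), not yet shown on an alkene-containing substrate.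

**Step 4**
Reactants: 5 tert-butyl (13E)-8α-hydroxy-2-oxolabd-13-en-15-oate
Product: 7 tert-butyl (13E)-2-oxolabda-8(17),13-dien-15-oate, via 8-chlorosulfite ester 6 (not isolated)
Conditions: SOCl2, pyridine, CH2Cl2, −78 °C
Reagents that add atoms: none
Why: Anti-elimination (E2) of the chlorosulfite: the equatorial 8α leaving group has no antiperiplanar ring hydrogen, only those of the axial C17 methyl, so the exocyclic 8(17)-alkene forms (minor endocyclic isomers are removed on AgNO3-impregnated silica); ketone, enoate and tert-butyl ester are inert at −78 °C.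

**Step 5**
Reactants: 7 tert-butyl (13E)-2-oxolabda-8(17),13-dien-15-oate
Product: 9 tert-butyl (13E)-2β-acetoxylabda-8(17),13-dien-15-oate, via lithium 2β-alkoxide 8 (not isolated)
Conditions: LiBH(s-Bu)3, THF, −78 °C; then Ac2O, DMAP (cat.), −78 °C to rt
Reagents that add atoms: acetic anhydride, CC(=O)OC(C)=O
Why: Substrate-controlled ketone reduction followed by in-flask O-acylation (reductive acetylation): the β face of C2 is blocked by the two syn-axial methyl groups at C4 and C10, so the bulky hydride adds from the α face and gives the axial 2β-alkoxide (2R), which as the lithium alkoxide is acylated far more easily than the hindered neutral alcohol; the β,β-disubstituted tert-butyl enoate resists hydride addition at −78 °C.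

**Step 6**
Reactants: 9 tert-butyl (13E)-2β-acetoxylabda-8(17),13-dien-15-oate
Product: 11 2β-acetoxylabda-8(17),13E-dien-15-oic acid, via trimethylsilyl ester 10 (not isolated)
Conditions: TMSOTf, 2,6-lutidine, CH2Cl2, 0 °C; then H2O, THF, rt
Reagents that add atoms: none
Why: Silyl triflate-mediated tert-butyl ester cleavage: O-silylation of the ester carbonyl and loss of isobutene under 2,6-lutidine buffering avoid protic acid that would isomerise the exocyclic alkene, the acetate is untouched, and the silyl ester is hydrolysed on aqueous work-up.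

**Compound list**
1 | (−)-sclareol, (13R)-labd-14-ene-8α,13-diol (5S,8R,9R,10S) | C[C@@]1(O)CC[C@H]2C(C)(C)CCC[C@]2(C)[C@H]1CC[C@@](C)(O)C=C | starting material
2 | 8α-hydroxy-14,15-dinorlabdan-13-one (methyl ketone on the C9 side chain, 8α-OH, 8β-methyl) | C[C@@]1(O)CC[C@H]2C(C)(C)CCC[C@]2(C)[C@H]1CCC(C)=O | intermediate
3 | tert-butyl diethylphosphonoacetate | CCOP(=O)(CC(=O)OC(C)(C)C)OCC | starting material
4 | tert-butyl (13E)-8α-hydroxylabd-13-en-15-oate | C[C@@]1(O)CC[C@H]2C(C)(C)CCC[C@]2(C)[C@H]1CC/C(C)=C/C(=O)OC(C)(C)C | intermediate
5 | tert-butyl (13E)-8α-hydroxy-2-oxolabd-13-en-15-oate | C[C@@]1(O)CC[C@H]2C(C)(C)CC(=O)C[C@]2(C)[C@H]1CC/C(C)=C/C(=O)OC(C)(C)C | intermediate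
6 | tert-butyl (13E)-8α-(chlorosulfinyloxy)-2-oxolabd-13-en-15-oate (8-chlorosulfite ester, not isolated) | C[C@@]1(OS(Cl)=O)CC[C@H]2C(C)(C)CC(=O)C[C@]2(C)[C@H]1CC/C(C)=C/C(=O)OC(C)(C)C | intermediate
7 | tert-butyl (13E)-2-oxolabda-8(17),13-dien-15-oate | C=C1CC[C@H]2C(C)(C)CC(=O)C[C@]2(C)[C@H]1CC/C(C)=C/C(=O)OC(C)(C)C | intermediate
8 | lithium 2β-alkoxide of tert-butyl (13E)-2β-hydroxylabda-8(17),13-dien-15-oate (not isolated) | [Li+].C=C1CC[C@H]2C(C)(C)C[C@@H]([O-])C[C@]2(C)[C@H]1CC/C(C)=C/C(=O)OC(C)(C)C | intermediate
9 | tert-butyl (13E)-2β-acetoxylabda-8(17),13-dien-15-oate | C=C1CC[C@H]2C(C)(C)C[C@@H](OC(C)=O)C[C@]2(C)[C@H]1CC/C(C)=C/C(=O)OC(C)(C)C | intermediate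
10 | trimethylsilyl (13E)-2β-acetoxylabda-8(17),13-dien-15-oate (not isolated) | C=C1CC[C@H]2C(C)(C)C[C@@H](OC(C)=O)C[C@]2(C)[C@H]1CC/C(C)=C/C(=O)O[Si](C)(C)C | intermediate
11 | 2β-acetoxylabda-8(17),13E-dien-15-oic acid (2R,5S,9S,10S) | C=C1CC[C@H]2C(C)(C)C[C@@H](OC(C)=O)C[C@]2(C)[C@H]1CC/C(C)=C/C(=O)O | target

**Step count and risks**
Total steps: 6. Longest linear sequence: 6 (1 to 11).

The three steps most likely to fail:

Step 3 (the proposed new electrochemical oxygenation). The risk is competing abstraction at C3 or at the allylic C12/C16 positions, or direct attack on the enoate. The fallback uses known chemistry and sets out from 2. The same mediated anodic oxygenation (quinuclidine, Me4NBF4, HFIP, MeCN, O2, RVC anode, Ni cathode) is run one stage earlier on the fully saturated ketol 2. This stays within the saturated ketone and lactone substrate class for which the method is established, and gives 8α-hydroxy-14,15-dinorlabdane-2,13-dione F1. Horner–Wadsworth–Emmons olefination with 3 (NaH, THF, 0 °C to rt) should then take only the unhindered C13 methyl ketone, because the C2 carbonyl is a 3,3,5,5-tetrasubstituted cyclohexanone flanked by two syn-axial methyl groups. This comes back to the route at 5.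

Step 5 (one-pot reductive acetylation). The risk is enolisation of the hindered ketone by the bulky borohydride, or incomplete acylation of the encumbered axial alkoxide. The fallback sets out from 7 and separates the two events. Reduction with NaBH4 (MeOH/THF, 0 °C) and aqueous work-up gives the isolated and purified alcohol tert-butyl (13E)-2β-hydroxylabda-8(17),13-dien-15-oate F2. The neutral alcohol is then acetylated in a separate nucleophile-catalysed acyl transfer (Ac2O, DMAP, Et3N, CH2Cl2, 40 °C). This comes back to the route at 9.

Step 1 (permanganate degradation). The risk is over-oxidation of the side chain and acid-promoted cyclodehydration of 2 to its cyclic enol ether. The fallback sets out from 1 and cleaves the side chain in two controlled stages. Ozonolysis (O3, CH2Cl2/MeOH, −78 °C; then Me2S) gives the α-hydroxy aldehyde (13R)-8α,13-dihydroxy-15-norlabdan-14-al F3. Periodate cleavage of the α-hydroxy aldehyde (NaIO4, THF/H2O, rt) then removes C14 as formic acid. This comes back to the route at 2.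

**Further compounds**
F1 | step 3 | 8α-hydroxy-14,15-dinorlabdane-2,13-dione | C[C@@]1(O)CC[C@H]2C(C)(C)CC(=O)C[C@]2(C)[C@H]1CCC(C)=O
F2 | step 5 | tert-butyl (13E)-2β-hydroxylabda-8(17),13-dien-15-oate | C=C1CC[C@H]2C(C)(C)C[C@@H](O)C[C@]2(C)[C@H]1CC/C(C)=C/C(=O)OC(C)(C)C
F3 | step 1 | (13R)-8α,13-dihydroxy-15-norlabdan-14-al | C[C@@]1(O)CC[C@H]2C(C)(C)CCC[C@]2(C)[C@H]1CC[C@@](C)(O)C=O
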